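## Retrosynthetic overview
1. Target 22 comes from Petasis methylenation of ketone 21. The exocyclic alkene goes in last so it cannot compete for HBr. Ketone 21 comes from Markovnikov, anti hydrobromination of the ring-B alkene in 20 (C9–Br trans to C10–Cl). The C10 chloride comes from a ketoreductase-derived allylic alcohol by SN2 with inversion.
2. Ring A (CMe2, C4–Br, C3–OH) comes from tandem cuprate methylation and α-bromination of enone 10, followed by ketoreductase reduction of α-bromoketone 12. Enone 10 comes from ketone 7 by Saegusa–Ito oxidation and Babler–Dauben transposition.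
3. The spiro quaternary centre C6 comes from enzymatic desymmetrization of the achiral spiro-1,3-dione 5. Dione 5 is made by double C-alkylation of cyclohexane-1,3-dione with Z-dibromide 3.
4. Ring order: ring A (the dione ring) exists first, ring B is formed by spiroannulation, the enzyme then sets C6, and ring-B halogens are installed last.

Assumptions (numbering of all intermediates follows the target spiro[5.5]undecane numbering):
- 4-Methyl-5,6-dihydro-2H-pyran-2-one (1) is available from a specialty supplier.
- A ketoreductase with the required selectivity can be found in a commercial KRED panel for each of the three enzymatic reductions.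

## Route

**Step 1**
Reactants: 1, 4-methyl-5,6-dihydro-2H-pyran-2-one
Product: 2, (2Z)-3-methylpent-2-ene-1,5-diol
Conditions: DIBAL-H (2.5 equiv), CH2Cl2, −78 → 0 °C; Rochelle salt work-up
Reagents that add atoms: none
Why: Excess DIBAL-H reduces the unsaturated lactone (via the lactol) 1,2 to the diol, and the cis (Z) alkene geometry is carried over from the ring; no stereocentre is formed.

**Step 2**
Reactants: 2, the Z-diol
Product: 3, (2Z)-1,5-dibromo-3-methylpent-2-ene
Conditions: (i) MsCl (2.4 equiv), Et3N, CH2Cl2, −40 °C; (ii) LiBr (6 equiv), THF, −20 °C → rt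
Reagents that add atoms: LiBr, [Li]Br (supplies Br)
Why: Both hydroxyls are sulfonylated before the allylic sulfonate can be trapped by the tail OH, and SN2 displacement at the two primary carbons leaves the Z alkene untouched (Finkelstein-type substitution).

**Step 3**
Reactants: 3, the Z-dibromide; 4, cyclohexane-1,3-dione
Product: 5, 9-methylspiro[5.5]undec-8-ene-1,5-dione (achiral, Cs; the two ring-A carbonyls are enantiotopic)
Conditions: Cs2CO3 (2.5 equiv), NaI (cat.), DMF, 25 → 60 °C, 0.02 M
Reagents that add atoms: none
Why: Intermolecular C-alkylation at the allylic bromide is followed by intramolecular 6-exo C-alkylation at the primary bromide (double alkylation of a 1,3-dicarbonyl, i.e. spiroannulation), and the Z geometry makes the cyclohexene ring closure possible.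

**Step 4**
Reactants: 5, spiro-dione
Product: 6, 1-hydroxy-9-methylspiro[5.5]undec-8-en-5-one; single enantiomer with C6 as in the target and C1–OH on the face opposite the C6–C11 bond (ring-A C1 is the carbinol, C5 the ketone)
Conditions: ketoreductase (KRED, NADPH-dependent, panel-selected), NADP+ (cat.), i-PrOH (10% v/v), 100 mM KPi pH 7.0, DMSO 10%, 30 °C
Reagents that add atoms: none
Why: The enzyme reduces one of the two enantiotopic carbonyls (desymmetrizing ketoreductase reduction), which makes C6 stereogenic and fixes its absolute configuration together with the carbinol; this is the first stereocentre of the route.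

**Step 5**
Reactants: 6, hydroxy-ketone
Product: 7, TBS ether of 6 (C1–OTBS)
Conditions: TBSOTf (1.5 equiv), 2,6-lutidine, CH2Cl2, −78 → 0 °C
Reagents that add atoms: TBSOTf, CC(C)(C)[Si](C)(C)OS(=O)(=O)C(F)(F)F
Why: The triflate silylates the neopentylic secondary alcohol, and no stereocentre is touched.

**Step 6**
Reactants: 7, TBS ether ketone
Product: 8, enone: 1-(TBSO)-9-methylspiro[5.5]undeca-3,8-dien-5-one (C5=O, C3=C4), C6 and C1 unchanged
Conditions: (i) LiHMDS, TMSCl, THF, −78 °C; (ii) Pd(OAc)2 (1 equiv), MeCN, rt
Reagents that add atoms: none (TMS is lost)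
Why: Saegusa–Ito oxidation is regiospecific because C6 is quaternary, so the silyl enol ether can only form toward C4, and no new stereocentre arises.

**Step 7**
Reactants: 8, enone
Product: 9, tertiary allylic alcohol (C5(OH)Me, C3=C4; C5 epimers, irrelevant)
Conditions: MeLi (2 equiv), anhydrous CeCl3 (2.2 equiv), THF, −78 °C
Reagents that add atoms: MeLi, [Li]C
Why: Organocerium 1,2-addition (Luche/Imamoto-type) to the hindered enone carbonyl avoids conjugate addition, and the new carbinol centre is destroyed in the next step.

**Step 8**
Reactants: 9, tertiary allylic alcohol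
Product: 10, 1-(TBSO)-5,9-dimethylspiro[5.5]undeca-4,8-dien-3-one (C3=O, C4=C5(Me)), C6 and C1 unchanged
Conditions: PCC (3 equiv), NaOAc, 4 Å MS, CH2Cl2, rt
Reagents that add atoms: none
Why: Babler–Dauben oxidative 1,3-transposition moves oxygen to C3 through the chromate ester and gives the β-methyl enone with the alkene at C4=C5; no stereocentre is formed.

**Step 9**
Reactants: 10, enone
Product: 11, C3 TMS enol ether of the 5,5-dimethyl ketone (C3(OTMS)=C4, C5Me2), C6 and C1 unchanged
Conditions: Me2CuLi (3 equiv, from CuI + 2 MeLi), TMSCl (4 equiv), THF, −78 → 0 °C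
Reagents that add atoms: Me2CuLi, C[Cu-]C.[Li+] (delivers CH3); TMSCl, C[Si](C)(C)Cl (TMS retained in 11)
Why: Cuprate 1,4-addition of methyl to the β-carbon C5 builds the gem-dimethyl group, and the resulting enolate is trapped as the C3=C4 silyl enol ether (conjugate addition with in situ silylation); no stereocentre is formed.

**Step 10**
Reactants: 11, silyl enol ether
Product: 12, 4-bromo-5,5,9-trimethyl-1-(TBSO)spiro[5.5]undec-8-en-3-one (C4–Br as in the target, C6 and C1 unchanged)
Conditions: NBS (1.05 equiv), THF, −78 °C, 30 min
Reagents that add atoms: NBS, O=C1CCC(=O)N1Br (supplies Br)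
Why: Electrophilic bromination of the silyl enol ether (Mukaiyama-type α-halogenation) sets C4–Br through axial attack on the half-chair, and this centre is epimerizable, so it is corrected in the next step.

**Step 11**
Reactants: 12, α-bromoketone
Product: 13, bromohydrin (C3–OH cis to C4–Br, as in the target)
Conditions: KRED (panel-selected), NADP+ (cat.), i-PrOH, KPi pH 7.0, DMSO 10%, 30 °C
Reagents that add atoms: none
Why: The enzyme reduces C3 by hydride transfer while the α-bromo centre C4 epimerizes through the enol, so one diastereomer is selected (dynamic kinetic resolution), which sets C3 and C4 with the cis relationship.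

**Step 12**
Reactants: 13, bromohydrin
Product: 14, the C3 acetate
Conditions: Ac2O (5 equiv), Et3N, DMAP (0.3 equiv), CH2Cl2, rt → 40 °C
Reagents that add atoms: Ac2O, CC(=O)OC(C)=O (acetyl retained)
Why: DMAP-catalysed acylation of the hindered secondary alcohol with retention at C3.

**Step 13**
Reactants: 14, ring-B alkene
Product: 15, C10 allylic alcohol (C8=C9 retained; C10 epimers)
Conditions: SeO2 (0.3 equiv), TBHP (5.5 M in decane, 4 equiv), CH2Cl2, rt, 24 h
Reagents that add atoms: TBHP, CC(C)(C)OO (source of the new C–O oxygen)
Why: Riley/Guillemonat allylic oxidation goes at the CH2 flanking the more substituted alkene carbon (C10), because the other allylic CH2 (C7) sits next to the quaternary spiro carbon; the C10 configuration is irrelevant because it is oxidised next.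

**Step 14**
Reactants: 15, allylic alcohol
Product: 16, ring-B enone (C10=O, C8=C9(Me))
Conditions: Dess–Martin periodinane (1.5 equiv), NaHCO3, CH2Cl2, rt
Reagents that add atoms: none
Why: DMP oxidation under neutral conditions erases the C10 epimer mixture.

**Step 15**
Reactants: 16, enone
Product: 17, C10 allylic alcohol as a single epimer (OH on the same face as the C6–C5 bond, so that inversion in Step 16 puts Cl on the target face)
Conditions: KRED (panel-selected), NADP+ (cat.), i-PrOH, KPi pH 7.0, 30 °C
Reagents that add atoms: none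
Why: Enzyme-controlled 1,2-reduction of the enone C=O sets C10, and the ring-A ketone is absent, so the chemoselectivity is trivial.

**Step 16**
Reactants: 17, allylic alcohol
Product: 18, C10 allylic chloride with Cl as in the target
Conditions: MsCl (1.5 equiv), 2,4,6-collidine, CH2Cl2, 0 °C; then LiCl (10 equiv), DMF, rt → 40 °C
Reagents that add atoms: LiCl, [Li]Cl (supplies Cl; MsCl is not retained)
Why: In situ mesylate displacement by chloride (Meyers-type SN2) inverts C10 and, because C9 is sp2, avoids neopentylic hindrance.

**Step 17**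
Reactants: 18, TBS ether
Product: 19, C1 alcohol
Conditions: HF·pyridine, pyridine/THF, 0 °C → rt, 48 h
Reagents that add atoms: none
Why: Fluoride-mediated desilylation under non-basic conditions leaves the acetate, alkyl halides and alkene unaffected.

**Step 18**
Reactants: 19, C1 alcohol
Product: 20, C1 ketone
Conditions: Dess–Martin periodinane (2 equiv), NaHCO3, CH2Cl2, rt
Reagents that add atoms: none
Why: Buffered DMP oxidation avoids E1cB loss of the β-acetate, and the transient C1 carbinol stereocentre is removed.

**Step 19**
Reactants: 20, ring-B alkene with C1 ketone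
Product: 21, ketone carrying C9(Me)(Br) and C10–Cl
Conditions: anhydrous HBr (2.5 equiv), CH2Cl2, −78 → −20 °C
Reagents that add atoms: HBr, Br (supplies Br)
Why: Markovnikov protonation at C8 gives the tertiary C9 cation, and bromide adds anti to the neighbouring C10–Cl (trans addition assisted by chlorine participation), which sets C9.

**Step 20**
Reactants: 21, ketone
Product: 22, 9-acetyllisoobtusol ((4,9-dibromo-10-chloro-5,5,9-trimethyl-1-methylidenespiro[5.5]undecan-3-yl) acetate)
Conditions: Cp2TiMe2 (4 equiv), toluene/THF 4:1, 65 °C, 16 h, dark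
Reagents that add atoms: Cp2TiMe2, C[Ti](C)([CH]1C=CC=C1)[CH]1C=CC=C1 (delivers =CH2)
Why: Petasis methylenation is neutral and chemoselective for the hindered ketone over the acetate and alkyl halides; no new stereocentre is formed.

## Compound list
1 | 4-methyl-5,6-dihydro-2H-pyran-2-one | CC1=CC(=O)OCC1 | starting material
2 | (2Z)-3-methylpent-2-ene-1,5-diol | OC/C=C(\CCO)C | intermediate
3 | (2Z)-1,5-dibromo-3-methylpent-2-ene | BrC/C=C(\CCBr)C | intermediate
4 | cyclohexane-1,3-dione | O=C1CCCC(=O)C1 | starting material
5 | 9-methylspiro[5.5]undec-8-ene-1,5-dione | O=C1CCCC(=O)C12CC=C(C)CC2 | intermediate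
6 | 1-hydroxy-9-methylspiro[5.5]undec-8-en-5-one | O[C@H]1CCCC(=O)[C@@]12CC=C(C)CC2 | intermediate
7 | 1-OTBS ether of 6 | CC(C)(C)[Si](C)(C)O[C@H]1CCCC(=O)[C@@]12CC=C(C)CC2 | intermediate
8 | 1-(TBSO)-9-methylspiro[5.5]undeca-3,8-dien-5-one | CC(C)(C)[Si](C)(C)O[C@H]1CC=CC(=O)[C@@]12CC=C(C)CC2 | intermediate
9 | C5-methyl tertiary allylic alcohol (C5 epimers) | CC(C)(C)[Si](C)(C)O[C@H]1CC=CC(C)(O)[C@@]12CC=C(C)CC2 | intermediate
10 | 1-(TBSO)-5,9-dimethylspiro[5.5]undeca-4,8-dien-3-one | CC(C)(C)[Si](C)(C)O[C@H]1CC(=O)C=C(C)[C@@]12CC=C(C)CC2 | intermediate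
11 | C3 TMS enol ether of the 5,5-dimethyl ketone | CC(C)(C)[Si](C)(C)O[C@H]1CC(O[Si](C)(C)C)=CC(C)(C)[C@@]12CC=C(C)CC2 | intermediate
12 | 4-bromo-5,5,9-trimethyl-1-(TBSO)spiro[5.5]undec-8-en-3-one | CC(C)(C)[Si](C)(C)O[C@H]1CC(=O)[C@H](Br)C(C)(C)[C@@]12CC=C(C)CC2 | intermediate
13 | cis-bromohydrin (3-OH, 4-Br) | CC(C)(C)[Si](C)(C)O[C@H]1C[C@H](O)[C@H](Br)C(C)(C)[C@@]12CC=C(C)CC2 | intermediate
14 | C3 acetate of 13 | CC(C)(C)[Si](C)(C)O[C@H]1C[C@H](OC(C)=O)[C@H](Br)C(C)(C)[C@@]12CC=C(C)CC2 | intermediate
15 | C10 allylic alcohol (epimers) | CC(C)(C)[Si](C)(C)O[C@H]1C[C@H](OC(C)=O)[C@H](Br)C(C)(C)[C@@]12CC=C(C)C(O)C2 | intermediate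
16 | C10 ring-B enone | CC(C)(C)[Si](C)(C)O[C@H]1C[C@H](OC(C)=O)[C@H](Br)C(C)(C)[C@@]12CC=C(C)C(=O)C2 | intermediate
17 | C10 allylic alcohol, single epimer | CC(C)(C)[Si](C)(C)O[C@H]1C[C@H](OC(C)=O)[C@H](Br)C(C)(C)[C@@]12CC=C(C)[C@H](O)C2 | intermediate
18 | C10 allylic chloride | CC(C)(C)[Si](C)(C)O[C@H]1C[C@H](OC(C)=O)[C@H](Br)C(C)(C)[C@@]12CC=C(C)[C@@H](Cl)C2 | intermediate
19 | C1 alcohol | O[C@H]1C[C@H](OC(C)=O)[C@H](Br)C(C)(C)[C@@]12CC=C(C)[C@@H](Cl)C2 | intermediate
20 | C1 ketone with ring-B alkene | O=C1C[C@H](OC(C)=O)[C@H](Br)C(C)(C)[C@@]12CC=C(C)[C@@H](Cl)C2 | intermediate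
21 | C1 ketone, tertiary bromide | O=C1C[C@H](OC(C)=O)[C@H](Br)C(C)(C)[C@@]12CC[C@](C)(Br)[C@@H](Cl)C2 | intermediate
22 | 9-acetyllisoobtusol | C=C1C[C@H](OC(C)=O)[C@H](Br)C(C)(C)[C@@]12CC[C@](C)(Br)[C@@H](Cl)C2 | target

## Totals
Total steps: 20. Longest linear sequence: 20 steps (1 → 2 → 3 → 5 → … → 22; cyclohexane-1,3-dione enters at step 3).

Three steps most likely to fail:
1. **Step 9 (vicinal quaternary centre by cuprate addition to a β,β-disubstituted enone next to the spiro carbon).**
   Fallback: change strategy to a dimedone-derived vinylogous ester carrying the CMe2 carbon from the start, close the spiro centre by intramolecular enolate/Pd allylic alkylation, and resolve the quaternary centre enzymatically.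
2. **Steps 10–11 (C4–Br configuration and the cis C3/C4 relationship via NBS bromination and KRED dynamic kinetic resolution).**
   Fallback: drop the ketone-based installation and form ring A by biomimetic bromonium-initiated cyclization (bromoperoxidase/H2O2/KBr or a BDSB-type reagent) of a C3-oxygenated prenyl precursor, which sets C4–Br and the C5–C6 bond together.
3. **Step 19 (hydrobromination regio- and stereochemistry next to an allylic chloride, and survival of the tertiary bromide and β-acetoxy ketone through Step 20).**
   Fallback: replace it with a chlorohydrin route: cis-dihydroxylate the ring-B alkene, make the cyclic sulfate, open it with chloride at C10, and convert the tertiary alcohol to bromide with retention through chlorine participation.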